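**The decision.** Leave the flask closed and stirring until 15 d, and add nothing. It holds substrate, solid reagent that supplies partner, and catalyst that interconverts target and isomer of the product.

| flask | substrate | solid reagent | catalyst | remark | time |
|---|---|---|---|---|---|
| Wednesday's | 0.011 M | 4 equiv | 0.11 mol% | run made earlier |  |
| Sunday's | 0.046 M | 4 equiv | 0.11 mol% | run made earlier |  |
| Monday's | 0.023 M | 4 equiv | 0.17 mol% | run made earlier |  |
| flask | 0.023 M | 4.00 equiv | 0.11 mol% |  | 15 d |

- Wednesday's (time / d: isomer of the product / %, target / %): 0.625: 6, 53; 1.67: 10, 79; 3.00: 10, 78; 5.00: 14, 78; 6.00: 13, 79; 10.0: 13, 77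
- Sunday's (time / d: isomer of the product / %, target / %): 0.625: 0, 25; 1.67: 1, 66; 3.00: 4, 93; 5.00: 2, 91; 6.00: 0, 94; 10.0: 2, 94
- Monday's (time / d: isomer of the product / %, target / %): 0.625: 7, 35; 1.25: 9, 75; 2.50: 7, 88; 5.00: 6, 88; 10.0: 6, 90

(each reading ± 2 percentage points)

- for target the crystals are counted in
- as a solid, counted per litre of solution: solid reagent, crystals
- steps thought possible: substrate + partner <-> target; substrate + partner <-> isomer of the product; target + catalyst <-> isomer of the product + catalyst; solid reagent <-> partner; crystals <-> target
- at the start none of the solid reagent is in solution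

* ratio of isomer of the product to target at 1.5 h
* ratio of isomer of the product to target at 15 d

**Frozen quantity.** Wednesday's run ends at 1.43 mM of [isomer of the product] and Monday's at about the same 1.38 mM, although Monday's run held more substrate and more catalyst. Their mean, 1.41 mM, is the isomer plateau: the concentration of isomer that stands once crystals have taken up the excess target.

**Expected state.** Divided by the charge, the plateau gives 6.11% isomer in this flask; over Monday's final target reading, that is a ratio of 0.0679 at 15 d, above the forecast's value below.

**Early ratio.** The earliest reading, at 0.625 d, comes later than 1.5 h, so the early ratio remains poorly read.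

**The forecast.** It gives 0.12 at 1.5 h and 0.066 at 15 d: “This looks like catalysed solution equilibrium with target held at its solubility, while crystals take up the rest.”

**The result.** substrate + partner ⇌ target (K = 70.0 M⁻¹, k = 92.0 M⁻¹ h⁻¹); substrate + partner ⇌ isomer of the product (K = 130 M⁻¹, k = 0.950 M⁻¹ h⁻¹); target + catalyst ⇌ isomer of the product + catalyst, rate k3*[catalyst]*[target] forward; the back reaction follows from the equilibrium constant (k = 6600 M⁻¹ h⁻¹); solid reagent ⇌ partner, rate k4*(cs4 - [partner]) while solid is left; crystals form when [partner] > cs4 (solubility = 9.00 mM, k = 0.0980 h⁻¹); crystals ⇌ target, rate k5*(cs5 - [target]) while solid is left; crystals form when [target] > cs5 (solubility = 0.700 mM, k = 3.90 h⁻¹)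

This flask gives 0.125 at 1.5 h and 0.0631 at 15 d, both as forecast. Its exchange between dissolved target and isomer of the product relaxes with a half-life of 0.112 d, short against 15 d, which is thermodynamic control. Its isomer stands at 1.30 mM, beside the plateau of 1.41 mM. For a neighbour charged with 0.039 M of substrate, the plateau gives 3.62%, and that flask holds 3.33% isomer at 15.0 d.

All runs were computed with constants of no real substance; scatter was added.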